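**Retrosynthetic overview**
1. Kazinol H comes from its 7-O-prenyl flavan. A final aromatic Claisen shift turns the prenyl ether, which until then protects the 7-OH, into the 6-(1,1-dimethylallyl) phenol.
2. Ring C is formed last, by invertive O1–C2 Mitsunobu closure of an (R)-1,3-diarylpropan-1-ol.
3. The (R)-carbinol comes from a one-flask union of a ring B aryl boronate, vinylmagnesium bromide and a ring A benzylic carbonate. A palladium-triggered 1,2-shift of the ring B aryl group from boron to carbon makes C1'–C2 and C3–C4 and sets C2.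
4. The ring B boronate comes from catechol: symmetric dibromination, then a dimethylpropargyl ether that closes the chromene ring (formed first), then borylation at C1' and prenylation at C2' of the two bromides in turn.
5. The ring A carbonate comes from resorcinol: formylation, 4-O-prenylation, reduction, double carbonate formation.

Assumption: the SMILES descriptor corresponds to (2S), and of the two purchasable antipodes of the ferrocenyl bisphosphine the one that delivers (R)-19 is fixed by a model run.

**Step 1**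
Reactants: 1 catechol (benzene-1,2-diol)
Product: 2 4,5-dibromobenzene-1,2-diol
Conditions: Br2 (2.05 equiv), AcOH, 0 °C to rt
Reagents that add atoms: bromine, BrBr
Why: Electrophilic aromatic bromination, in which each OH directs para, so two equivalents give only the symmetric 4,5-dibromide that carries halogen at the future C1' and C2'.

**Step 2**
Reactants: 2 4,5-dibromobenzene-1,2-diol (1.5 equiv); 3 3-chloro-3-methylbut-1-yne
Product: 4 4,5-dibromo-2-[(2-methylbut-3-yn-2-yl)oxy]phenol
Conditions: K2CO3 (1.1 equiv), KI (10 mol %), CuCl (2 mol %), acetone, 56 °C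
Reagents that add atoms: none
Why: Copper-assisted Williamson-type O-alkylation with a tertiary propargylic chloride; because 2 is symmetric either OH gives the same mono-ether, and the excess of 2 (recovered) suppresses the bis-ether.

**Step 3**
Reactants: 4 4,5-dibromo-2-[(2-methylbut-3-yn-2-yl)oxy]phenol
Product: 6 tert-butyl[(5,6-dibromo-2,2-dimethyl-2H-chromen-8-yl)oxy]dimethylsilane, via 5,6-dibromo-2,2-dimethyl-2H-chromen-8-ol 5 (not isolated)
Conditions: DMF, 150 °C, 8 h; cool to rt; imidazole, TBSCl
Reagents that add atoms: tert-butyldimethylsilyl chloride, CC(C)(C)[Si](C)(C)Cl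
Why: Aryl propargyl ether Claisen cascade ([3,3] shift, 1,5-H shift, oxa-6π closure), which can only reach the single free ortho carbon, so one chromene forms and its phenol is silylated in the same DMF solution.

**Step 4**
Reactants: 6 tert-butyl[(5,6-dibromo-2,2-dimethyl-2H-chromen-8-yl)oxy]dimethylsilane
Product: 7 {[5-bromo-2,2-dimethyl-6-(4,4,5,5-tetramethyl-1,3,2-dioxaborolan-2-yl)-2H-chromen-8-yl]oxy}(tert-butyl)dimethylsilane
Conditions: B2pin2 (1.0 equiv), PdCl2(dppf) (3 mol %), KOAc (3 equiv), 1,4-dioxane, 80 °C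
Reagents that add atoms: bis(pinacolato)diboron, CC1(C)OB(OC1(C)C)B1OC(C)(C)C(C)(C)O1
Why: Miyaura borylation under steric control: both bromides sit para to an oxygen donor, but C6–Br has an ortho hydrogen while C5–Br is wedged between Br and the peri vinyl carbon, so oxidative addition should take place at C6 and the still more crowded product does not react again.

**Step 5**
Reactants: 7 the 5-bromo-6-boryl chromene; 8 prenyl bromide (1-bromo-3-methylbut-2-ene)
Product: 10 tert-butyl{[2,2-dimethyl-5-(3-methylbut-2-en-1-yl)-6-(4,4,5,5-tetramethyl-1,3,2-dioxaborolan-2-yl)-2H-chromen-8-yl]oxy}dimethylsilane, via prenylzinc bromide 9 (not isolated)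
Conditions: 8, Zn dust, LiCl, THF, 0 °C; then 7, Pd(OAc)2 (2 mol %), CPhos (4 mol %), THF, rt to 40 °C
Reagents that add atoms: none
Why: Linear-selective Negishi coupling of an allylzinc halide; without base the pinacol boronate does not transmetalate, and the bulky biaryl phosphine accepts di-ortho-substituted aryl bromides and gives the unbranched prenyl arene.

**Step 6**
Reactants: 11 resorcinol (benzene-1,3-diol)
Product: 13 2,4-dihydroxybenzaldehyde, via aryl iminium chloride 12 (not isolated)
Conditions: POCl3, DMF, MeCN, −15 °C to rt; then H2O, 50 °C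
Reagents that add atoms: N,N-dimethylformamide, CN(C)C=O; water, O
Why: Vilsmeier–Haack formylation at the carbon ortho to one OH and para to the other, which supplies the future C4.

**Step 7**
Reactants: 13 2,4-dihydroxybenzaldehyde; 8 prenyl bromide
Product: 14 2-hydroxy-4-[(3-methylbut-2-en-1-yl)oxy]benzaldehyde
Conditions: K2CO3 (1.1 equiv), acetone, 56 °C
Reagents that add atoms: none
Why: Williamson ether synthesis, selective for the 4-OH because the 2-OH is held in a hydrogen bond to the aldehyde.

**Step 8**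
Reactants: 14 2-hydroxy-4-[(3-methylbut-2-en-1-yl)oxy]benzaldehyde
Product: 15 2-(hydroxymethyl)-5-[(3-methylbut-2-en-1-yl)oxy]phenol
Conditions: NaBH4, THF/MeOH, 0 °C; neutral work-up, used crude
Reagents that add atoms: none
Why: Borohydride reduction of the aldehyde, which leaves the prenyl ether untouched.

**Step 9**
Reactants: 15 2-(hydroxymethyl)-5-[(3-methylbut-2-en-1-yl)oxy]phenol
Product: 16 2-[(methoxycarbonyl)oxy]-4-[(3-methylbut-2-en-1-yl)oxy]benzyl methyl carbonate
Conditions: ClCO2Me (2.5 equiv), pyridine, CH2Cl2, 0 °C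
Reagents that add atoms: methyl chloroformate, COC(=O)Cl
Why: Double O-acylation with one reagent, which makes the benzylic leaving group and masks O1 as a base-labile aryl carbonate, so that no quinone methide can form.

**Step 10**
Reactants: 10 the ring B aryl boronate; 17 vinylmagnesium bromide; 16 the ring A bis(methyl carbonate)
Product: 20 (R)-1-[8-hydroxy-2,2-dimethyl-5-(3-methylbut-2-en-1-yl)-2H-chromen-6-yl]-3-{2-hydroxy-4-[(3-methylbut-2-en-1-yl)oxy]phenyl}propan-1-ol, via vinylboron ate complex 18 (not isolated), via (R)-boronic ester 19 (not isolated)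
Conditions: 10, 17 (1.0 equiv), THF, 0 °C to rt; NaOTf (2 equiv), DMSO; 16 (1.1 equiv), Pd(OAc)2 (3 mol %), MandyPhos-type ferrocenyl bisphosphine with bis(3,5-dimethyl-4-methoxyphenyl)phosphino groups (3.6 mol %), 45 °C; then MeOH, 3 M NaOH, 30 % H2O2, 0 °C to rt
Reagents that add atoms: hydrogen peroxide, OO
Why: Proposed new method: zerovalent palladium ionises the electron-rich benzylic carbonate (loss of CO2 and methoxide) to a cationic eta-3-benzyl complex of divalent palladium held by the chiral bisphosphine, this cation binds one face of the vinyl group of 18 and triggers an anti 1,2-shift of the chromenyl group from boron to the alpha carbon (C1'–C2 bond, C2 stereocentre), and benzyl–alkyl reductive elimination closes C3–C4 to give (R)-19, after which retentive oxidation gives the (R)-alcohol while NaOH/MeOH strips the aryl carbonate and the phenolic silyl ether; the closest known reaction type is the enantioselective conjunctive cross-coupling of vinylboron ate complexes (palladium with aryl or alkenyl triflates and propargylic carbonates, nickel with alkyl iodides), which to my knowledge has not been shown with benzylic electrophiles.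

**Step 11**
Reactants: 20 the (R)-triol
Product: 21 6-{(2S)-7-[(3-methylbut-2-en-1-yl)oxy]chroman-2-yl}-2,2-dimethyl-5-(3-methylbut-2-en-1-yl)-2H-chromen-8-ol
Conditions: PPh3 (1.5 equiv), DIAD (1.5 equiv), toluene/THF, 0.01 M, −10 °C to rt
Reagents that add atoms: none
Why: Intramolecular Mitsunobu etherification, in which the ortho phenol displaces the activated benzylic oxygen with inversion, (R) to (S); the six-ring closure at high dilution outruns the remote 5'-OH, and low temperature in a weakly polar solvent holds back ionisation.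

**Step 12**
Reactants: 21 the (2S)-7-O-prenyl flavan
Product: 23 kazinol H, via ortho-dienone 22 (not isolated)
Conditions: N,N-diethylaniline, 185 °C, sealed tube, argon, 2 h
Reagents that add atoms: none
Why: Aromatic Claisen rearrangement with allyl inversion followed by tautomerisation; C6 is preferred because C8 lies between two oxygens and would have to accept a quaternary carbon (2-alkoxy-4-prenyloxyarenes are known to rearrange para to the 2-alkoxy group), the amine solvent prevents acid-induced cyclisation, and C2 is not touched.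

**Compound list**
1 | catechol | Oc1ccccc1O | starting material
2 | 4,5-dibromobenzene-1,2-diol | Oc1cc(Br)c(Br)cc1O | intermediate
3 | 3-chloro-3-methylbut-1-yne | C#CC(C)(C)Cl | starting material
4 | 4,5-dibromo-2-[(2-methylbut-3-yn-2-yl)oxy]phenol | C#CC(C)(C)Oc1cc(Br)c(Br)cc1O | intermediate
5 | 5,6-dibromo-2,2-dimethyl-2H-chromen-8-ol (not isolated) | CC1(C)C=Cc2c(O1)c(O)cc(Br)c2Br | intermediate
6 | tert-butyl[(5,6-dibromo-2,2-dimethyl-2H-chromen-8-yl)oxy]dimethylsilane | CC1(C)C=Cc2c(O1)c(O[Si](C)(C)C(C)(C)C)cc(Br)c2Br | intermediate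
7 | 5-bromo-6-(pinacolboryl)-8-(TBS-oxy)-2,2-dimethyl-2H-chromene | CC1(C)C=Cc2c(O1)c(O[Si](C)(C)C(C)(C)C)cc(B3OC(C)(C)C(C)(C)O3)c2Br | intermediate
8 | prenyl bromide | CC(C)=CCBr | starting material
9 | prenylzinc bromide (not isolated) | CC(C)=CC[Zn]Br | intermediate
10 | 5-prenyl-6-(pinacolboryl)-8-(TBS-oxy)-2,2-dimethyl-2H-chromene | CC1(C)C=Cc2c(O1)c(O[Si](C)(C)C(C)(C)C)cc(B3OC(C)(C)C(C)(C)O3)c2CC=C(C)C | intermediate
11 | resorcinol | Oc1cccc(O)c1 | starting material
12 | (2,4-dihydroxybenzylidene)dimethyliminium chloride (not isolated) | C[N+](C)=Cc1ccc(O)cc1O.[Cl-] | intermediate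
13 | 2,4-dihydroxybenzaldehyde | O=Cc1ccc(O)cc1O | intermediate
14 | 2-hydroxy-4-(prenyloxy)benzaldehyde | O=Cc1ccc(OCC=C(C)C)cc1O | intermediate
15 | 2-(hydroxymethyl)-5-(prenyloxy)phenol | OCc1ccc(OCC=C(C)C)cc1O | intermediate
16 | 2-[(methoxycarbonyl)oxy]-4-(prenyloxy)benzyl methyl carbonate | COC(=O)OCc1ccc(OCC=C(C)C)cc1OC(=O)OC | intermediate
17 | vinylmagnesium bromide | C=C[Mg]Br | starting material
18 | bromomagnesium aryl(vinyl)(pinacolato)borate (not isolated) | C=C[B-]1(c2cc(O[Si](C)(C)C(C)(C)C)c3c(c2CC=C(C)C)C=CC(C)(C)O3)OC(C)(C)C(C)(C)O1.[Mg+]Br | intermediate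
19 | (R)-1-aryl-3-arylpropyl pinacol boronate (not isolated) | CC1(C)OB(OC1(C)C)[C@@H](c1cc(O[Si](C)(C)C(C)(C)C)c2c(c1CC=C(C)C)C=CC(C)(C)O2)CCc1ccc(OCC=C(C)C)cc1OC(=O)OC | intermediate
20 | (R)-triol | O[C@@H](c1cc(O)c2c(c1CC=C(C)C)C=CC(C)(C)O2)CCc1ccc(OCC=C(C)C)cc1O | intermediate
21 | (2S)-7-O-prenyl flavan | CC(C)=CCOc1ccc2c(c1)O[C@H](c1cc(O)c3c(c1CC=C(C)C)C=CC(C)(C)O3)CC2 | intermediate
22 | (2S)-6-(2-methylbut-3-en-2-yl)-ortho-dienone, both C6 epimers (not isolated) | O=C1C=C2O[C@H](c3cc(O)c4c(c3CC=C(C)C)C=CC(C)(C)O4)CCC2=CC1C(C)(C)C=C | intermediate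
23 | kazinol H, 6-[(2S)-7-hydroxy-6-(2-methylbut-3-en-2-yl)chroman-2-yl]-2,2-dimethyl-5-(3-methylbut-2-en-1-yl)-2H-chromen-8-ol | C=CC(C)(C)c1cc2c(cc1O)O[C@H](c1cc(O)c3c(c1CC=C(C)C)C=CC(C)(C)O3)CC2 | target

**Totals:** 12 steps. The longest linear sequence is 8 steps (steps 1–5, then 10–12).

**Three steps most likely to fail**

**Step 10 (the proposed new step).**
- Failure modes: plain Suzuki-type transfer of vinyl or aryl to the benzyl palladium species; beta-hydride elimination before the benzyl–alkyl reductive elimination; and a racemic outer-sphere or quinone-methide pathway if the aryl carbonate is lost early.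
- The fallback uses only known chemistry. It sets out from 10 and 14 and comes back at 20.
- Acylative Suzuki–Miyaura coupling of 10 with acetic anhydride (Pd(OAc)2, P(4-MeOC6H4)3, THF/H2O) gives 1-{8-[(tert-butyldimethylsilyl)oxy]-2,2-dimethyl-5-(3-methylbut-2-en-1-yl)-2H-chromen-6-yl}ethan-1-one F1.
- Claisen–Schmidt condensation of this ketone with 14 (KOH, EtOH, rt, the phenolic silyl ether falls off) gives (E)-1-[8-hydroxy-2,2-dimethyl-5-prenyl-2H-chromen-6-yl]-3-[2-hydroxy-4-(prenyloxy)phenyl]prop-2-en-1-one F2.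
- Copper hydride conjugate reduction ([(Ph3P)CuH]6, PhSiH3, toluene) spares the isolated alkenes and gives the saturated ketone 1-[8-hydroxy-2,2-dimethyl-5-prenyl-2H-chromen-6-yl]-3-[2-hydroxy-4-(prenyloxy)phenyl]propan-1-one F3.
- Asymmetric transfer hydrogenation with RuCl[(R,R)-TsDPEN](p-cymene) in HCO2H/Et3N gives (R)-20.

**Step 4 (site selectivity between two neighbouring bromides).**
- The fallback replaces steric control at palladium by electronic control in a halogen–metal exchange. It sets out from 5 (isolated this time) and comes back at 7.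
- Compound 5 is deprotonated with MeMgCl and treated with iPrMgCl·LiCl at −15 °C.
- The phenoxide lies para to C5 and disfavours a carbanion there, so exchange occurs at C6, which is also the less crowded site.
- Quenching with iPrOBpin gives 5-bromo-2,2-dimethyl-6-(4,4,5,5-tetramethyl-1,3,2-dioxaborolan-2-yl)-2H-chromen-8-ol F4, which TBSCl/imidazole converts into 7.

**Step 12 (competing C8 attack, and thermal cyclisation of the product to a dihydrobenzofuran).**
- The fallback brings in the 1,1-dimethylallyl group by cross-coupling on ring A before the union, so that no sigmatropic step is needed. It sets out from 13 and 8 and comes back at 23.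
- Bromination of 13 (Br2, AcOH) gives 5-bromo-2,4-dihydroxybenzaldehyde F5.
- Prenyl bromide 8 is converted (Mg, iPrOBpin, THF, Barbier mode) into prenylboronic acid pinacol ester F6.
- Branched-selective Suzuki–Miyaura coupling of the two (Pd(OAc)2, bulky biaryl phosphine, K3PO4, MeCN/H2O, 70 °C) gives 2,4-dihydroxy-5-(2-methylbut-3-en-2-yl)benzaldehyde F7.
- NaBH4 gives 4-(hydroxymethyl)-6-(2-methylbut-3-en-2-yl)benzene-1,3-diol F8.
- ClCO2Me/pyridine gives the corresponding tris(methyl carbonate) F9.
- This carbonate takes the place of 16 in step 10 and gives, by way of the (R)-boronic ester F10, the (R)-tetraol F11.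
- Mitsunobu closure as in step 11 leads directly to 23.

**Further compounds**
F1 | step 10 | 1-{8-[(tert-butyldimethylsilyl)oxy]-2,2-dimethyl-5-(3-methylbut-2-en-1-yl)-2H-chromen-6-yl}ethan-1-one | CC(=O)c1cc(O[Si](C)(C)C(C)(C)C)c2c(c1CC=C(C)C)C=CC(C)(C)O2
F2 | step 10 | (E)-1-[8-hydroxy-2,2-dimethyl-5-prenyl-2H-chromen-6-yl]-3-[2-hydroxy-4-(prenyloxy)phenyl]prop-2-en-1-one | O=C(/C=C/c1ccc(OCC=C(C)C)cc1O)c1cc(O)c2c(c1CC=C(C)C)C=CC(C)(C)O2
F3 | step 10 | 1-[8-hydroxy-2,2-dimethyl-5-prenyl-2H-chromen-6-yl]-3-[2-hydroxy-4-(prenyloxy)phenyl]propan-1-one | O=C(CCc1ccc(OCC=C(C)C)cc1O)c1cc(O)c2c(c1CC=C(C)C)C=CC(C)(C)O2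
F4 | step 4 | 5-bromo-2,2-dimethyl-6-(4,4,5,5-tetramethyl-1,3,2-dioxaborolan-2-yl)-2H-chromen-8-ol | CC1(C)C=Cc2c(O1)c(O)cc(B3OC(C)(C)C(C)(C)O3)c2Br
F5 | step 12 | 5-bromo-2,4-dihydroxybenzaldehyde | O=Cc1cc(Br)c(O)cc1O
F6 | step 12 | prenylboronic acid pinacol ester | CC(C)=CCB1OC(C)(C)C(C)(C)O1
F7 | step 12 | 2,4-dihydroxy-5-(2-methylbut-3-en-2-yl)benzaldehyde | C=CC(C)(C)c1cc(C=O)c(O)cc1O
F8 | step 12 | 4-(hydroxymethyl)-6-(2-methylbut-3-en-2-yl)benzene-1,3-diol | C=CC(C)(C)c1cc(CO)c(O)cc1O
F9 | step 12 | 2,4-bis[(methoxycarbonyl)oxy]-5-(2-methylbut-3-en-2-yl)benzyl methyl carbonate | C=CC(C)(C)c1cc(COC(=O)OC)c(OC(=O)OC)cc1OC(=O)OC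
F10 | step 12 | (R)-boronic ester carrying the 1,1-dimethylallyl ring A | CC1(C)OB(OC1(C)C)[C@@H](c1cc(O[Si](C)(C)C(C)(C)C)c2c(c1CC=C(C)C)C=CC(C)(C)O2)CCc1cc(C(C)(C)C=C)c(OC(=O)OC)cc1OC(=O)OC
F11 | step 12 | (R)-4-{3-hydroxy-3-[8-hydroxy-2,2-dimethyl-5-prenyl-2H-chromen-6-yl]propyl}-6-(2-methylbut-3-en-2-yl)benzene-1,3-diol | O[C@@H](c1cc(O)c2c(c1CC=C(C)C)C=CC(C)(C)O2)CCc1cc(C(C)(C)C=C)c(O)cc1O
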